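## Structural features

The target 9 is a 2,3-dihydro-1-benzofuran: a five-membered ring O1–C2–C3–C3a–C7a fused along C3a–C7a to a benzo ring. It carries a 3,4,5-trimethoxyphenyl group on C2, a hydroxymethyl group on C3 and an (E)-3-hydroxyprop-1-enyl chain on C5, para to O1. C2 (R) and C3 (S) are adjacent stereocentres, with the aryl and hydroxymethyl groups on opposite faces of the ring (trans). C2 is benzylic and also bears the aryloxy oxygen, so acid can ionise the C2–O1 bond; the side chain is a para-alkoxy cinnamyl alcohol, which also ionises and oligomerises under acid. At the ester oxidation level the C3–H is acidic and O1 is a β-leaving group, so strong base can open the ring by elimination and erase both centres, while oxidants can aromatise the ring to the benzofuran. No functional group near C2/C3 can direct a reagent, so the real difficulty is absolute control of this isolated trans pair without passing through the aromatic benzofuran. The key step exploits the fact that O1 on C2 and the exocyclic carbon on C3 are vicinal and anti across C2–C3. This is the pattern left when a phenol oxygen and a carbonyl carbon add to opposite faces of an (E)-stilbene alkene whose carbons become C2 and C3 and whose phenol ring becomes the benzo ring. Both primary alcohols are reduced methyl esters in disguise, so the carbonyl carbon introduced at C3 and a C5 enoate can be unmasked together.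

## Logic of the disconnections

9 to 8. No skeletal bond is cut. The two CH2OH carbons are taken back to CO2Me carbons. The reason is that a carbonylative ring closure delivers C3 as an ester, and an enoate at C5 is the alkene that an electrophilic palladium catalyst is least likely to touch. The gain is that one reduction reveals both alcohols and no protecting group is needed. The demand on the forward step is clean 1,2-reduction of the enoate and of the more hindered C3 ester without epimerisation or ring opening at C3.

8 to 5 + 6 + 7. The bonds cut are O1–C2 and C3–C(carbonyl), together with the acyl C–OMe bond. Cutting here removes the ring and both stereocentres at once and leads to a flat, achiral (E)-stilbene. 5 is kept as the free phenol, since that oxygen is the nucleophile. Its C5 chain is kept at the enoate level for three reasons: the electron-poor enoate resists oxypalladation, it makes the phenol ring less prone to oxidation by the quinone oxidant, and its methyl ester matches 7 so no ester exchange can occur. An allylic alcohol or allylic ether in that position would invite ionisation by the metal, so no change to 5 is proposed. The forward step must select one alkene face through the chiral ligand, must add oxygen and carbon anti, and must insert 6 faster than β-hydride elimination occurs.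

5 to 3 + 4. The bond cut is the one between the phenol ring carbon (the future C3a) and the alkene carbon (the future C3). This is a Heck transform; it fixes the (E)-geometry and splits the molecule into two pieces of similar size. The forward step must tolerate the free ortho-phenol and must react at the terminal alkene of 4 in preference to the enoate of 3.

3 to 1 + 2. The bond cut is the enoate C=C. A Wittig transform with a stabilised ylide returns an aldehyde that already has bromine and hydroxyl in the required 1,2-relationship. The forward step must be (E)-selective and must tolerate the acidic phenol.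

## Other disconnections considered

Alternative 1: The cut removes C2 as a one-carbon unit. Bonds C2–C3 and O1–C2 are broken, leaving an ortho-quinone methide (O1, C7a, C3a, C3) and a benzylic sulfur ylide. In the forward step Cs2CO3 would expel sulfinate from the sulfone A2 to unveil the methide and would deprotonate the sulfonium salt A3 (one enantiomer of a C2-symmetric thiolane, drawn as 2R,5R for definiteness). The ylide carbon would add to the methide carbon, and the phenoxide would then displace the thiolane in an SN2 closure to give the silyl ether A1.
- In favour: the step is metal-free and convergent, and the trans arrangement should follow from an anti betaine and invertive closure. Annulations of this kind between ortho-quinone methides and sulfur ylides are an established reaction class, so on precedent this alternative is the better of the two.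
- Also better: A1 has C3 already at the alcohol oxidation level. It has no acidic C3–H beside a carbonyl, so it is configurationally more robust than 8.
- Against it here: the methide from A2 carries an sp3 CH2O substituent rather than an aryl group and can leak to a 2-vinylphenol by hydrogen shift. The chirality is stoichiometric, and its transfer from a semi-stabilised benzylic ylide to a planar methide is uncertain.
- Structure: it forms the same ring, two bonds and both stereocentres, which equals the chosen plan.
- Mechanism: polar and stepwise with reagent control, against catalytic ligand control in the chosen plan.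
- Step economy: A2 would need about four steps and A3 one. After A1, chain installation at the bromide, ester reduction and desilylation add three more. That is roughly twice the length of the chosen route.

Alternative 2: The cut dismantles the benzo ring. Bonds C3a–C7a and C4–C5 are broken, so the arene arises from a 2-pyrone (the future C7a, C7, C6, C5) and a tethered terminal alkyne (the future C3a and C4). On heating the precursor A5, the alkyne would add across C3 and C6 of the pyrone. The bridged lactone would then lose CO2 to give the ester A4.
- In favour: no reagent or catalyst is needed, the tether dictates regiochemistry, and no toxic gas is used, which makes it operationally the safer step. It closes two rings in one operation against one ring in the chosen key step, so on ring count it is the better.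
- Also in favour: the step creates no stereocentre and so carries no selectivity risk of its own.
- Against it here: both stereocentres must be built beforehand into the acyclic (1R,2S) array of A5. The ether link must be made at an ionisable secondary benzylic carbon attached to a hydroxypyrone. The propargylic centre could scramble through propargyl–allene isomerisation at the temperature an unactivated alkyne requires.
- Structure: an elegant de novo arene, but the C5 ester of A4 is two carbons short of the side chain.
- Mechanism: pericyclic and predictable, which is a genuine advantage over an untested catalytic cycle.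
- Step economy: reduction, oxidation, olefination, reduction and desilylation follow the key step, on top of a multi-step synthesis of A5. It is clearly the longest of the routes considered.

Alternative 3: The cut is C3–C3a. In the forward sense this bond forms when the ring A carbon C4a of the flavanone A7 migrates from C4 to C3. With PhI(OAc)2 and H2SO4 in trimethyl orthoformate, the enol ether of A7 would be attacked at C3 by the iodane anti to the C2 aryl group. Ring A would then shift as the iodine leaving group departs, and the oxocarbenium at C4 would be captured as the methyl ester A6.
- In favour: this is a known reaction type for flavanones, so on precedent it is the better. The trans outcome is built into the mechanism. C2 would be set earlier by a known type of catalytic asymmetric conjugate addition of an arylboronic acid to a chromone and would relay to C3.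
- Equal: a Heck reaction of A6 with an acrylate ester would give 8, so the end game is shared and the step count (four) equals that of the chosen plan.
- Against it here: the strongly acidic, oxidising medium can open the flavanone reversibly to the open-chain enone and so erode C2 before rearrangement. A shift of ring B from C2 to C3 and dehydrogenation of the pyranone ring compete. The electron-rich trimethoxyphenyl ring is exposed to the iodane, which is used stoichiometrically.
- Structure: one skeletal bond and one new stereocentre in the key step, against two and two.
- Mechanism: substrate-controlled cationic rearrangement starting from an enantioenriched precursor, against catalyst control starting from achiral 5.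
- Step economy: equal. The chosen plan is preferred only for its bond-forming economy and because its stereochemical information is created late, under non-acidic conditions.

Key step: step 3

Assumption: the route is written for the bis(oxazoline) enantiomer that directs O1 to the alkene face that gives (2R).
Remark: 8 is (2R,3R) and 9 is (2R,3S) with the same spatial arrangement. The descriptor at C3 changes only because CH2OH ranks below C2 whereas CO2Me ranks above it. The structures of 5 and 8 were checked against 9 and needed no correction.

Step 1
Reactants: 1 3-bromo-4-hydroxybenzaldehyde; 2 methyl (triphenylphosphoranylidene)acetate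
Product: 3 methyl (E)-3-(3-bromo-4-hydroxyphenyl)prop-2-enoate
Conditions: 2 (1.3 equiv), toluene, 90 °C
Reagents that add atoms: none
Why: Wittig olefination with a stabilised ylide, whose reversible oxaphosphetane formation favours the (E)-enoate; the ylide is too weak a base to be quenched by the phenol in toluene, so no protecting group is needed.

Step 2
Reactants: 3 methyl (E)-3-(3-bromo-4-hydroxyphenyl)prop-2-enoate; 4 3,4,5-trimethoxystyrene
Product: 5 methyl (E)-3-{4-hydroxy-3-[(E)-2-(3,4,5-trimethoxyphenyl)ethenyl]phenyl}prop-2-enoate
Conditions: Pd(OAc)2 (5 mol %), P(o-tol)3 (10 mol %), NaOAc (1.5 equiv), 4 (1.3 equiv), DMF, 110 °C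
Reagents that add atoms: none
Why: Mizoroki–Heck reaction: oxidative addition at the C–Br bond of 3, syn carbopalladation of 4 at its unsubstituted carbon and syn β-hydride elimination give the (E)-stilbene; the terminal styrene reacts far faster than the β-substituted, electron-poor enoate of 3, and acetate leaves the phenol largely protonated.

Step 3
Reactants: 5 methyl (E)-3-{4-hydroxy-3-[(E)-2-(3,4,5-trimethoxyphenyl)ethenyl]phenyl}prop-2-enoate; 6 carbon monoxide; 7 methanol
Product: 8 methyl (2R,3R)-5-[(E)-3-methoxy-3-oxoprop-1-en-1-yl]-2-(3,4,5-trimethoxyphenyl)-2,3-dihydro-1-benzofuran-3-carboxylate (trans)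
Conditions: Pd(OCOCF3)2 (10 mol %), the appropriate enantiomer of C2-symmetric 2,2′-(propane-2,2-diyl)bis(4-phenyl-4,5-dihydro-1,3-oxazole) (12 mol %), p-benzoquinone (1.5 equiv), CO (10 bar), MeOH–CH2Cl2 1:1, 0 °C to rt
Reagents that add atoms: none
Why: Proposed new method: divalent palladium bound to the bis(oxazoline) coordinates the electron-rich stilbene alkene of 5 and the phenol oxygen attacks C2 on the face opposite the metal, closing the ring O1–C2–C3–C3a–C7a in a 5-endo-trig mode (the only ring size open to this oxygen, which fixes the regiochemistry) and leaving a benzylic C3–Pd bond that can rest as an η3-benzyl; 6 then inserts into C3–Pd with retention, 7 cleaves the acyl–palladium bond to the methyl ester, and p-benzoquinone returns zerovalent palladium to the divalent state. The closest known reaction types are the palladium-catalysed intramolecular alkoxycarbonylation of hydroxy alkenes with Pd(OCOCF3)2, a bis(oxazoline) and p-benzoquinone, and the palladium-mediated oxidative cyclisation of 2-hydroxystilbenes to 2-arylbenzofurans; the new element is their merger on a 1,2-diarylethene in a 5-endo closure with asymmetric induction. C2 is set by the ligand, which decides the alkene face the metal binds and hence the face from which O1 arrives; C3 is set relative to C2 by anti oxypalladation of the (E)-alkene followed by retentive insertion, which places the aryl group and the ester trans, also the thermodynamically preferred arrangement. The step needs insertion of 6 to outpace β-hydride elimination of the syn C2–H (which would aromatise the ring), helped by CO pressure, low temperature and the non-basic trifluoroacetate medium; it also needs chemoselection between the two alkenes, secured because the enoate is electron-poor and has no internal nucleophile within reach.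

Step 4
Reactants: 8 methyl (2R,3R)-5-[(E)-3-methoxy-3-oxoprop-1-en-1-yl]-2-(3,4,5-trimethoxyphenyl)-2,3-dihydro-1-benzofuran-3-carboxylate
Product: 9 (E)-3-[(2R,3S)-3-(hydroxymethyl)-2-(3,4,5-trimethoxyphenyl)-2,3-dihydro-1-benzofuran-5-yl]prop-2-en-1-ol (trans)
Conditions: iBu2AlH (6 equiv), CH2Cl2, −78 °C to 0 °C; aq. potassium sodium tartrate
Reagents that add atoms: none
Why: Ester-to-alcohol reduction with iBu2AlH, which reduces the enoate 1,2 to the allylic alcohol without conjugate reduction and takes the C3 ester to the hydroxymethyl group; no bond at C2 or C3 is touched, so the trans arrangement is carried over and only the descriptor at C3 changes (R to S).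

## Compound list

1 | 3-bromo-4-hydroxybenzaldehyde | O=Cc1ccc(O)c(Br)c1 | starting material
2 | methyl (triphenylphosphoranylidene)acetate | COC(=O)C=P(c1ccccc1)(c1ccccc1)c1ccccc1 | starting material
3 | methyl (E)-3-(3-bromo-4-hydroxyphenyl)prop-2-enoate | COC(=O)/C=C/c1ccc(O)c(Br)c1 | intermediate
4 | 3,4,5-trimethoxystyrene (5-ethenyl-1,2,3-trimethoxybenzene) | COc1cc(C=C)cc(OC)c1OC | starting material
5 | methyl (E)-3-{4-hydroxy-3-[(E)-2-(3,4,5-trimethoxyphenyl)ethenyl]phenyl}prop-2-enoate | COc1cc(/C=C/c2cc(/C=C/C(=O)OC)ccc2O)cc(OC)c1OC | intermediate
6 | carbon monoxide | [C-]#[O+] | starting material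
7 | methanol | CO | starting material
8 | methyl (2R,3R)-5-[(E)-3-methoxy-3-oxoprop-1-en-1-yl]-2-(3,4,5-trimethoxyphenyl)-2,3-dihydro-1-benzofuran-3-carboxylate | COc1cc([C@@H]2Oc3ccc(/C=C/C(=O)OC)cc3[C@H]2C(=O)OC)cc(OC)c1OC | intermediate
9 | (E)-3-[(2R,3S)-3-(hydroxymethyl)-2-(3,4,5-trimethoxyphenyl)-2,3-dihydro-1-benzofuran-5-yl]prop-2-en-1-ol | COc1cc([C@@H]2Oc3ccc(/C=C/CO)cc3[C@H]2CO)cc(OC)c1OC | target

## Step count and risk assessment

Total step count: 4. Longest linear sequence: 4 steps (1 to 3 to 5 to 8 to 9).

Step 3 (key step, proposed new method).
- What may go wrong: β-hydride elimination from the C3–palladium intermediate may outrun insertion of 6 and aromatise the new ring, because anti oxypalladation places the C2–H syn to the metal.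
- Facial selectivity may be poor, since the ligand has to distinguish the faces of a 1,2-diarylethene in an unusual 5-endo closure.
- Intermolecular methoxycarbonylation of the stilbene may compete.
- If oxypalladation ran syn, the cis relationship would result. Brief equilibration at C3 with catalytic NaOMe in MeOH should correct this, at the cost of some risk of ring opening by β-elimination.
- Fallback (known chemistry, sets out from 3 and returns at 8): enantioselective intramolecular C–H insertion of an aryl diazoacetate. 3 would be O-alkylated with 3,4,5-trimethoxybenzyl chloride (K2CO3, DMF) to the benzyl ether methyl (E)-3-{3-bromo-4-[(3,4,5-trimethoxyphenyl)methoxy]phenyl}prop-2-enoate F1. Negishi-type coupling of the bromide with the Reformatsky reagent BrZnCH2CO2Me (Pd2(dba)3, XPhos, THF) would give the arylacetate methyl (E)-3-{3-(2-methoxy-2-oxoethyl)-4-[(3,4,5-trimethoxyphenyl)methoxy]phenyl}prop-2-enoate F2. Diazo transfer (4-acetamidobenzenesulfonyl azide, DBU, MeCN) would give the aryl diazoacetate methyl (E)-3-{3-(1-diazo-2-methoxy-2-oxoethyl)-4-[(3,4,5-trimethoxyphenyl)methoxy]phenyl}prop-2-enoate F3. With dirhodium tetrakis[N-phthaloyl-(S)-tert-leucinate] (or its enantiomer, whichever leads to the 2R series) in toluene at low temperature, the carbene should insert into the benzylic C–H bond of the ether, forming C2–C3, to give the cis ester methyl (2R,3S)-5-[(E)-3-methoxy-3-oxoprop-1-en-1-yl]-2-(3,4,5-trimethoxyphenyl)-2,3-dihydro-1-benzofuran-3-carboxylate F4. Equilibration at C3 (cat. NaOMe, MeOH, 0 °C) would then give the trans ester 8.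

Step 2 (Heck coupling).
- What may go wrong: oxidative addition at the electron-rich ortho-bromophenol may be sluggish, and phenoxide may deactivate the catalyst. Arylation at the internal carbon of 4 or a second arylation would lower the regiochemical purity.
- Fallback (sets out from 4 and returns at 5): the coupling is changed from alkene C–H arylation to a cross-coupling of a preformed alkenylboron reagent. Cross-metathesis of 4 with vinylboronic acid pinacol ester (second-generation Grubbs catalyst, CH2Cl2, 40 °C) would give 4,4,5,5-tetramethyl-2-[(E)-2-(3,4,5-trimethoxyphenyl)ethenyl]-1,3,2-dioxaborolane F5. Suzuki–Miyaura coupling of F5 with 3 (PdCl2(dppf), K3PO4, dioxane–H2O, 80 °C) would then give 5 with the (E)-geometry fixed in advance.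

Step 4 (double reduction).
- What may go wrong: reduction of the hindered C3 ester may be incomplete, leaving aldehyde-level material that is prone to β-elimination on work-up. The para-alkoxy cinnamyl alcohol may ionise during acidic work-up or on silica, with loss of material.
- Fallback (sets out from 8 and returns at 9): the diol is isolated as a stable derivative instead of as the free alcohol. After the same reduction with excess iBu2AlH and tartrate work-up, the crude diol would be acetylated (Ac2O, pyridine, cat. DMAP) to the diacetate [(2R,3S)-5-[(E)-3-acetoxyprop-1-en-1-yl]-2-(3,4,5-trimethoxyphenyl)-2,3-dihydro-1-benzofuran-3-yl]methyl acetate F6. F6 would be purified and then cleaved under neutral-to-basic conditions (cat. K2CO3, MeOH, 0 °C) to give 9.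

## Further compounds

F1 | step 3 | methyl (E)-3-{3-bromo-4-[(3,4,5-trimethoxyphenyl)methoxy]phenyl}prop-2-enoate | COC(=O)/C=C/c1ccc(OCc2cc(OC)c(OC)c(OC)c2)c(Br)c1
F2 | step 3 | methyl (E)-3-{3-(2-methoxy-2-oxoethyl)-4-[(3,4,5-trimethoxyphenyl)methoxy]phenyl}prop-2-enoate | COC(=O)/C=C/c1ccc(OCc2cc(OC)c(OC)c(OC)c2)c(CC(=O)OC)c1
F3 | step 3 | methyl (E)-3-{3-(1-diazo-2-methoxy-2-oxoethyl)-4-[(3,4,5-trimethoxyphenyl)methoxy]phenyl}prop-2-enoate | COC(=O)/C=C/c1ccc(OCc2cc(OC)c(OC)c(OC)c2)c(C(=[N+]=[N-])C(=O)OC)c1
F4 | step 3 | methyl (2R,3S)-5-[(E)-3-methoxy-3-oxoprop-1-en-1-yl]-2-(3,4,5-trimethoxyphenyl)-2,3-dihydro-1-benzofuran-3-carboxylate (cis) | COc1cc([C@@H]2Oc3ccc(/C=C/C(=O)OC)cc3[C@@H]2C(=O)OC)cc(OC)c1OC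
F5 | step 2 | 4,4,5,5-tetramethyl-2-[(E)-2-(3,4,5-trimethoxyphenyl)ethenyl]-1,3,2-dioxaborolane | COc1cc(/C=C/B2OC(C)(C)C(C)(C)O2)cc(OC)c1OC
F6 | step 4 | [(2R,3S)-5-[(E)-3-acetoxyprop-1-en-1-yl]-2-(3,4,5-trimethoxyphenyl)-2,3-dihydro-1-benzofuran-3-yl]methyl acetate | COc1cc([C@@H]2Oc3ccc(/C=C/COC(C)=O)cc3[C@H]2COC(C)=O)cc(OC)c1OC
A1 | alternative 1 | tert-butyl{[(2R,3S)-5-bromo-2-(3,4,5-trimethoxyphenyl)-2,3-dihydro-1-benzofuran-3-yl]methoxy}dimethylsilane | COc1cc([C@@H]2Oc3ccc(Br)cc3[C@H]2CO[Si](C)(C)C(C)(C)C)cc(OC)c1OC
A2 | alternative 1 | 4-bromo-2-[2-(tert-butyldimethylsilyloxy)-1-(4-methylbenzenesulfonyl)ethyl]phenol (racemic) | Cc1ccc(S(=O)(=O)C(CO[Si](C)(C)C(C)(C)C)c2cc(Br)ccc2O)cc1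
A3 | alternative 1 | (2R,5R)-2,5-dimethyl-1-[(3,4,5-trimethoxyphenyl)methyl]thiolan-1-ium bromide | COc1cc(C[S+]2[C@H](C)CC[C@H]2C)cc(OC)c1OC.[Br-]
A4 | alternative 2 | methyl (2R,3S)-3-[(tert-butyldimethylsilyloxy)methyl]-2-(3,4,5-trimethoxyphenyl)-2,3-dihydro-1-benzofuran-5-carboxylate | COc1cc([C@@H]2Oc3ccc(C(=O)OC)cc3[C@H]2CO[Si](C)(C)C(C)(C)C)cc(OC)c1OC
A5 | alternative 2 | methyl 5-{[(1R,2S)-2-[(tert-butyldimethylsilyloxy)methyl]-1-(3,4,5-trimethoxyphenyl)but-3-yn-1-yl]oxy}-6-oxo-6H-pyran-2-carboxylate | COC(=O)C1=CC=C(O[C@@H](c2cc(OC)c(OC)c(OC)c2)[C@H](CO[Si](C)(C)C(C)(C)C)C#C)C(=O)O1
A6 | alternative 3 | methyl (2R,3R)-5-bromo-2-(3,4,5-trimethoxyphenyl)-2,3-dihydro-1-benzofuran-3-carboxylate | COc1cc([C@@H]2Oc3ccc(Br)cc3[C@H]2C(=O)OC)cc(OC)c1OC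
A7 | alternative 3 | (2R)-6-bromo-2-(3,4,5-trimethoxyphenyl)-2,3-dihydro-4H-chromen-4-one | COc1cc([C@@H]2Oc3ccc(Br)cc3C(=O)C2)cc(OC)c1OC
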